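The numbers in the tables stem from a simulated flask for substances that don't exist, noise included.

If you take over autumn and winter, read cJ/cX, not cJ alone.

| flask | X | L | Z | remark | time |
|---|---|---|---|---|---|
| beta | 0.20 M | 0.31 M | 0.10 mM | run made earlier |  |
| delta | 0.20 M | 0.33 M | 0.10 mM | run made earlier |  |
| autumn | 0.20 M | 0.220 M | 0.10 mM |  | 20 min |
| winter | 0.20 M | 0.290 M | 0.10 mM |  | 20 min |

| run | time / min | Q / % | J / % | X / % | E / % |
|---|---|---|---|---|---|
| beta | 0.833 | 0.1 | 7.4 | 86.3 | 0 |
| beta | 2.50 | 0 | 17.3 | 64.9 | 0.5 |
| beta | 5.00 | 0.7 | 27.4 | 43.2 | 1.8 |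
| beta | 8.00 | 0.6 | 34.4 | 26.7 | 4.9 |
| beta | 10.0 | 0.7 | 37.0 | 19.9 | 6.7 |
| delta | 0.833 | 0.2 | 7.0 | 86.4 | 0.1 |
| delta | 2.50 | 0.5 | 17.3 | 65.0 | 0.2 |
| delta | 5.00 | 0.5 | 28.0 | 43.7 | 2.7 |
| delta | 8.00 | 0.1 | 34.3 | 26.8 | 5.2 |
| delta | 10.0 | 0.8 | 35.6 | 20.2 | 7.0 |

(readings scatter by 0.3 percentage points)

- percentages count the X that a species holds: one Q counts as two
- a reading of X is of its free form alone

1. which of these there is most of at the end, counted by the X in it, autumn (J / X / Q / E)
2. which of these there is most of at the end, counted by the X in it, winter (J / X / Q / E)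
3. the largest of these amounts at the end, in percent of the X charged, autumn
4. the largest of these amounts at the end, in percent of the X charged, winter

J forms from X and leaves as E. I take E's rate to follow cL·cJ, a pseudo-first-order drain on J, though beta and delta lie too close in L to test that. Over the run, J + E divided by the time integral of X gives the making constant, and E divided by cL times the integral of J gives the drain constant per cL. Their quotient is the crossing concentration: 1.00 M from beta and 0.992 M from delta, so I carry 0.998 M. By this reckoning, which carries the scatter of the readings, J stops climbing when cJ/cX reaches the crossing ratio w/cL, which with L as charged is 4.54 in autumn and 3.44 in winter.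

Extending beta's last fall of X puts X near 4.58% at 20 min. Beta's J at 10.0 min over that estimate mixes two moments and gives 8.08, above both ratios, so I expect J near its peak when you come. Beta's last J is 37.0% against 6.7% of E, so I expect J to lead in both flasks. I expect more J in autumn than in winter, because autumn's ratio is larger. Do not add L: winter, with more L than autumn, has the lower ratio.

The forecast gives J at 36% in autumn and J at 38% in winter, holding that “J leads among the listed species”. I differ on the order of the two flasks.

The flasks give J at 41.5% in autumn and J at 38.2% in winter.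

    X ⇌ G (K = 4.00, k = 0.00140 s⁻¹)
    X + J → Q (k = 3.10 × 10⁻⁴ M⁻¹ s⁻¹)
    L + Z + J → Z + E (k = 15.0 M⁻² s⁻¹)
    X + Z → Z + J (k = 15.0 M⁻¹ s⁻¹)

In autumn at 20.0 min, cJ/cX is 5.73 against a crossing ratio of 5.11 with L at 89% of its charge, and J is made at 0.882 of the rate it is used, after being made 7.92 times faster than used at 4.26 min. In the same flask read at 50 min, cJ/cX is 9.73 against 6.30, and J has come down to 35.5%.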